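The plan rests on cutting the C3–C4 bond of ring C. Both carbons are at carbonyl oxidation level, because the 3-hydroxychromone is the enol of a chromane-3,4-dione. They therefore have like polarity and must be joined by umpolung. A carbene-catalysed intramolecular crossed benzoin converts the ring A formyl carbon (C4) into an acyl-anion equivalent that attacks a tethered aldehyde (C3). One operation forms C3–C4, closes ring C and installs the C3 oxygen. The precursor is a racemic dialdehyde: 2,3,4-tris(benzyloxy)benzaldehyde whose 6-oxygen (O1) bears a CH(CHO)(4-benzyloxyphenyl) group, released by buffered double oxidation of a diol. Oxidation, sulfation of the only free hydroxyl and hydrogenolysis complete the synthesis.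

Key step: step 7

Assumption: C2 is carried as the racemate because C2 and C3 both become sp2 in step 8; the sulfate is handled as its triethylammonium salt and converted into the free hydrogen sulfate drawn for the target only at the very end.

Step 1
Reactants: 1 3,4,5-tris(benzyloxy)benzaldehyde
Product: 3 3,4,5-tris(benzyloxy)phenol, via aryl formate 2 (not isolated)
Conditions: mCPBA, CH2Cl2, 0 °C to rt; aq. NaHCO3 wash; then K2CO3 (cat.), MeOH, rt
Reagents that add atoms: mCPBA, O=C(OO)c1cccc(Cl)c1
Why: Baeyer–Villiger (Dakin-type) oxidation in which the electron-rich aryl group, activated by its para benzyloxy group, migrates in preference to hydride, after which the labile aryl formate is cleaved by base-catalysed methanolysis without touching the benzyl ethers.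

Step 2
Reactants: 3 3,4,5-tris(benzyloxy)phenol
Product: 4 2,3,4-tris(benzyloxy)-6-hydroxybenzaldehyde
Conditions: MgCl2 (anhydrous), Et3N, paraformaldehyde, MeCN, reflux; then 1 M HCl
Reagents that add atoms: paraformaldehyde (as formaldehyde), C=O
Why: Casnati–Skattebøl ortho-formylation, in which the magnesium phenoxide delivers formaldehyde only to an ortho carbon and a second formaldehyde oxidises the benzylic alkoxide by hydride transfer; the two ortho positions of 3 are equivalent, so only one salicylaldehyde can form.

Step 3
Reactants: 5 racemic 4-hydroxymandelic acid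
Product: 6 racemic benzyl 2-[4-(benzyloxy)phenyl]-2-hydroxyacetate
Conditions: BnBr (2.1 equiv), K2CO3 (2.2 equiv), DMF, rt
Reagents that add atoms: benzyl bromide, BrCc1ccccc1
Why: Williamson-type O-alkylation in which carbonate deprotonates only the carboxylic acid and the phenol, so both are benzylated while the far less acidic secondary alcohol stays free; the ester group is a spectator that is reduced away in step 5.

Step 4
Reactants: 4 2,3,4-tris(benzyloxy)-6-hydroxybenzaldehyde; 6 racemic benzyl 2-[4-(benzyloxy)phenyl]-2-hydroxyacetate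
Product: 7 racemic benzyl 2-[4-(benzyloxy)phenyl]-2-[3,4,5-tris(benzyloxy)-2-formylphenoxy]acetate
Conditions: PPh3, DIAD, THF, 0 °C to rt
Reagents that add atoms: none
Why: Mitsunobu etherification in which the acidic phenol of 4 displaces the activated benzylic alpha-hydroxy ester by SN2 under essentially neutral conditions, which avoids a base-induced aldol of the acidic C2–H onto the formyl group; the O1–C2 centre is racemic by design.

Step 5
Reactants: 7 racemic benzyl 2-[4-(benzyloxy)phenyl]-2-[3,4,5-tris(benzyloxy)-2-formylphenoxy]acetate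
Product: 8 racemic 2-[4-(benzyloxy)phenyl]-2-[3,4,5-tris(benzyloxy)-2-(hydroxymethyl)phenoxy]ethan-1-ol
Conditions: LiAlH4, THF, 0 °C; H2O/aq. NaOH work-up; Et3N-deactivated silica
Reagents that add atoms: none
Why: Hydride reduction that takes the aldehyde and the ester to primary alcohols in one operation, so the two carbonyl groups need not be told apart, while aryl benzyl ethers and the aryl alkyl ether are inert to LiAlH4.

Step 6
Reactants: 8 racemic 2-[4-(benzyloxy)phenyl]-2-[3,4,5-tris(benzyloxy)-2-(hydroxymethyl)phenoxy]ethan-1-ol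
Product: 9 racemic 2,3,4-tris(benzyloxy)-6-{1-[4-(benzyloxy)phenyl]-2-oxoethoxy}benzaldehyde
Conditions: Dess–Martin periodinane (2.4 equiv), pyridine, CH2Cl2, 0 °C to rt; cold aq. Na2S2O3/NaHCO3 wash; used at once without chromatography
Reagents that add atoms: none
Why: Dess–Martin oxidation of both primary alcohols in a pyridine-buffered, non-aqueous medium that stops at the aldehyde stage and should neither ionise the electron-rich benzylic position nor appreciably enolise the C2–H.

Step 7
Reactants: 9 racemic 2,3,4-tris(benzyloxy)-6-{1-[4-(benzyloxy)phenyl]-2-oxoethoxy}benzaldehyde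
Product: 10 rac-(2R,3R)-5,6,7-tris(benzyloxy)-2-[4-(benzyloxy)phenyl]-3-hydroxychroman-4-one (trans)
Conditions: 3-ethyl-5-(2-hydroxyethyl)-4-methylthiazolium bromide (20 mol%), Et3N (50 mol%), THF/t-BuOH, 0.02 M, 50 °C, argon
Reagents that add atoms: none
Why: Proposed new method: the thiazol-2-ylidene adds to the ring A formyl carbon (C4), proton transfer gives the aryl-conjugated Breslow enaminol, this acyl-anion equivalent attacks the inductively activated C3 aldehyde, and collapse of the adduct expels the carbene to leave the C4 ketone beside the C3 carbinol. The closest known reaction type is the carbene-catalysed intramolecular crossed benzoin of 2-(2-oxoalkoxy)benzaldehydes, an aldehyde–ketone union that gives 3-substituted 3-hydroxychroman-4-ones; an aldehyde acceptor carrying an alpha-aryloxy leaving group and an acidic alpha-hydrogen has not been shown. Ring C closes in the 6-exo-trig mode. The new C3 centre is governed by the C2 aryl group, which takes a pseudo-equatorial place in a half-chair transition state, and since the addition is reversible and C3 is epimerisable the diequatorial trans isomer should dominate, although both centres vanish in step 8. The selectivity needed is that C4 and not C3 becomes the donor, because an enaminol at C3 would expel the ring A aryloxide irreversibly; the substrate helps through the doubly branched C2 that screens the C3 formyl group and through aryl conjugation that makes only the C4 adduct easy to deprotonate, while a thiazolylidene with one small N-substituent can still reach a formyl group flanked by O1 and the 5-benzyloxy group. The weak amine base and the protic cosolvent keep enolisation at C2 low, and the 5-exo aldol that enolisation could cause ends at a quaternary C2 that cannot dehydrate, so it stays reversible and drains into the more stable vinylogous-ester ketone 10.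

Step 8
Reactants: 10 rac-(2R,3R)-5,6,7-tris(benzyloxy)-2-[4-(benzyloxy)phenyl]-3-hydroxychroman-4-one
Product: 12 5,6,7-tris(benzyloxy)-2-[4-(benzyloxy)phenyl]-3-hydroxy-4H-chromen-4-one, via chromane-3,4-dione 11 (not isolated)
Conditions: Dess–Martin periodinane (1.2 equiv), CH2Cl2, 0 °C to rt; aq. NaHCO3 wash
Reagents that add atoms: none
Why: Dess–Martin oxidation of an acyloin to a 1,2-diketone, whose C2–H (flanked by O1, ring B and the C3 ketone) should tautomerise spontaneously to the aromatic 3-hydroxy-4-pyranone, erasing C2 and C3 and funnelling any stereo- or regioisomeric acyloin from step 7 into one compound.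

Step 9
Reactants: 12 5,6,7-tris(benzyloxy)-2-[4-(benzyloxy)phenyl]-3-hydroxy-4H-chromen-4-one
Product: 13 triethylammonium 5,6,7-tris(benzyloxy)-2-[4-(benzyloxy)phenyl]-4-oxo-4H-chromen-3-yl sulfate
Conditions: SO3·NEt3 (4 equiv), DMF, 55 °C; silica, CH2Cl2/MeOH/Et3N
Reagents that add atoms: sulfur trioxide–triethylamine complex, CC[N+](CC)(CC)S(=O)(=O)[O-]
Why: O-sulfation with a sulfur trioxide–amine complex, regioselective because the 3-OH is the only free hydroxyl of 12, giving the monoester as a stable, organic-soluble ammonium salt.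

Step 10
Reactants: 13 triethylammonium 5,6,7-tris(benzyloxy)-2-[4-(benzyloxy)phenyl]-4-oxo-4H-chromen-3-yl sulfate
Product: 15 5,6,7-trihydroxy-2-(4-hydroxyphenyl)-4-oxo-4H-chromen-3-yl hydrogen sulfate (6-hydroxykaempferol 3-sulfate), via triethylammonium salt 14 (not isolated)
Conditions: H2 (1 atm), 10% Pd/C, degassed THF/MeOH, rt; filter under argon; sulfonic acid cation-exchange resin (H+ form), MeOH/H2O, 0 °C; freeze-dry
Reagents that add atoms: none
Why: Catalytic hydrogenolysis of aryl benzyl ethers followed by cation exchange, in which sulfate monoester salts and the tetrasubstituted C2=C3 bond of the pyranone are not reduced at one atmosphere of hydrogen and brief cold contact with the resin swaps triethylammonium for a proton.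

Compound list
1 | 3,4,5-tris(benzyloxy)benzaldehyde | O=Cc1cc(OCc2ccccc2)c(OCc2ccccc2)c(OCc2ccccc2)c1 | starting material
2 | 3,4,5-tris(benzyloxy)phenyl formate (not isolated) | O=COc1cc(OCc2ccccc2)c(OCc2ccccc2)c(OCc2ccccc2)c1 | intermediate
3 | 3,4,5-tris(benzyloxy)phenol | Oc1cc(OCc2ccccc2)c(OCc2ccccc2)c(OCc2ccccc2)c1 | intermediate
4 | 2,3,4-tris(benzyloxy)-6-hydroxybenzaldehyde | O=Cc1c(O)cc(OCc2ccccc2)c(OCc2ccccc2)c1OCc1ccccc1 | intermediate
5 | 4-hydroxymandelic acid, racemic | OC(C(=O)O)c1ccc(O)cc1 | starting material
6 | benzyl 2-[4-(benzyloxy)phenyl]-2-hydroxyacetate, racemic | OC(C(=O)OCc1ccccc1)c1ccc(OCc2ccccc2)cc1 | intermediate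
7 | benzyl 2-[4-(benzyloxy)phenyl]-2-[3,4,5-tris(benzyloxy)-2-formylphenoxy]acetate, racemic | O=Cc1c(OC(C(=O)OCc2ccccc2)c2ccc(OCc3ccccc3)cc2)cc(OCc2ccccc2)c(OCc2ccccc2)c1OCc1ccccc1 | intermediate
8 | 2-[4-(benzyloxy)phenyl]-2-[3,4,5-tris(benzyloxy)-2-(hydroxymethyl)phenoxy]ethan-1-ol, racemic | OCc1c(OC(CO)c2ccc(OCc3ccccc3)cc2)cc(OCc2ccccc2)c(OCc2ccccc2)c1OCc1ccccc1 | intermediate
9 | 2,3,4-tris(benzyloxy)-6-{1-[4-(benzyloxy)phenyl]-2-oxoethoxy}benzaldehyde, racemic | O=Cc1c(OC(C=O)c2ccc(OCc3ccccc3)cc2)cc(OCc2ccccc2)c(OCc2ccccc2)c1OCc1ccccc1 | intermediate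
10 | rac-(2R,3R)-5,6,7-tris(benzyloxy)-2-[4-(benzyloxy)phenyl]-3-hydroxychroman-4-one, trans, one enantiomer drawn | O=C1c2c(OCc3ccccc3)c(OCc3ccccc3)c(OCc3ccccc3)cc2O[C@H](c2ccc(OCc3ccccc3)cc2)[C@H]1O | intermediate
11 | 5,6,7-tris(benzyloxy)-2-[4-(benzyloxy)phenyl]chromane-3,4-dione (not isolated) | O=C1C(=O)c2c(OCc3ccccc3)c(OCc3ccccc3)c(OCc3ccccc3)cc2OC1c1ccc(OCc2ccccc2)cc1 | intermediate
12 | 5,6,7-tris(benzyloxy)-2-[4-(benzyloxy)phenyl]-3-hydroxy-4H-chromen-4-one | O=c1c(O)c(-c2ccc(OCc3ccccc3)cc2)oc2cc(OCc3ccccc3)c(OCc3ccccc3)c(OCc3ccccc3)c12 | intermediate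
13 | triethylammonium 5,6,7-tris(benzyloxy)-2-[4-(benzyloxy)phenyl]-4-oxo-4H-chromen-3-yl sulfate | O=c1c(OS(=O)(=O)[O-])c(-c2ccc(OCc3ccccc3)cc2)oc2cc(OCc3ccccc3)c(OCc3ccccc3)c(OCc3ccccc3)c12.CC[NH+](CC)CC | intermediate
14 | triethylammonium 5,6,7-trihydroxy-2-(4-hydroxyphenyl)-4-oxo-4H-chromen-3-yl sulfate (not isolated) | O=c1c(OS(=O)(=O)[O-])c(-c2ccc(O)cc2)oc2cc(O)c(O)c(O)c12.CC[NH+](CC)CC | intermediate
15 | 5,6,7-trihydroxy-2-(4-hydroxyphenyl)-4-oxo-4H-chromen-3-yl hydrogen sulfate | O=c1c(OS(=O)(=O)O)c(-c2ccc(O)cc2)oc2cc(O)c(O)c(O)c12 | target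

Total step count: 10. Longest linear sequence: 9 steps (steps 1, 2, 4, 5, 6, 7, 8, 9, 10, from 1 to 15); step 3 is the one-step side branch.

Steps most likely to fail

1. Step 7.
- Risk: the carbene may engage the C3 aldehyde, whose enaminol then expels the ring A aryloxide in an irreversible internal redox. Alternatively, the formyl group shielded by two ortho oxygens may simply not turn over while slow enolisation at C2 erodes the material.
- Fallback: it sets out from dialdehyde 9 and makes the same C3–C4 bond reductively instead of by umpolung. SmI2 (2.5 equiv) in THF/t-BuOH at −78 °C to 0 °C reduces the more easily reduced ring A aldehyde to its ketyl. The ketyl couples with the neighbouring aldehyde in a six-ring pinacol cyclisation, an established reaction of 1,6-dialdehydes that includes alpha-oxygenated ones. This gives 5,6,7-tris(benzyloxy)-2-[4-(benzyloxy)phenyl]chromane-3,4-diol F1 as a diastereomer mixture.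
- Return to the route: IBX in DMSO at rt, which oxidises 1,2-diols to 1,2-diketones without glycol cleavage, takes both carbinols to dione 11. The dione tautomerises, and the route is rejoined at flavonol 12.

2. Step 6.
- Risk: the half-oxidised material may close to a seven-membered lactol and be over-oxidised, the very electron-rich benzylic alcohol may ionise, and the dialdehyde may enolise, hydrate or autoxidise during work-up.
- Fallback: it sets out from ester aldehyde 7 and uses neither a diol nor an oxidant. HC(OMe)3 with catalytic pyridinium p-toluenesulfonate in MeOH masks the ring A aldehyde as benzyl 2-[4-(benzyloxy)phenyl]-2-[3,4,5-tris(benzyloxy)-2-(dimethoxymethyl)phenoxy]acetate F2. DIBAL-H (1.1 equiv) in toluene at −78 °C stops at the chelated hemiacetal aluminate typical of alpha-oxygenated esters. A cold quench then gives 2-[4-(benzyloxy)phenyl]-2-[3,4,5-tris(benzyloxy)-2-(dimethoxymethyl)phenoxy]acetaldehyde F3.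
- Return to the route: the acetal of this strongly donor-substituted arene hydrolyses on wet silica gel with a trace of oxalic acid in CH2Cl2, mild enough for the aliphatic aldehyde. The route is rejoined at 9.

3. Step 10.
- Risk: the fourfold hydrogenolysis of an ionic substrate may stall on a fouled catalyst, with slow solvolytic loss of the sulfate and air oxidation of the trihydroxylated ring A during the prolonged handling.
- Fallback: it sets out from flavonol 12 and carries the sulfate as a neutral, chromatographable diester. 2,2,2-Trichloroethyl chlorosulfate, Et3N and DMAP in THF give 5,6,7-tris(benzyloxy)-2-[4-(benzyloxy)phenyl]-4-oxo-4H-chromen-3-yl 2,2,2-trichloroethyl sulfate F4. Transfer hydrogenolysis with 10% Pd/C and HCO2NH4 in MeOH/THF is a known way to unmask such aryl sulfate diesters. It releases the trichloroethyl group and the four benzyl groups together in a near-neutral buffered medium, giving ammonium 5,6,7-trihydroxy-2-(4-hydroxyphenyl)-4-oxo-4H-chromen-3-yl sulfate F5.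
- Return to the route: the same cold cation exchange rejoins the route at 15.

Further compounds
F1 | step 7 | 5,6,7-tris(benzyloxy)-2-[4-(benzyloxy)phenyl]chromane-3,4-diol (diastereomer mixture, racemic) | OC1c2c(OCc3ccccc3)c(OCc3ccccc3)c(OCc3ccccc3)cc2OC(c2ccc(OCc3ccccc3)cc2)C1O
F2 | step 6 | benzyl 2-[4-(benzyloxy)phenyl]-2-[3,4,5-tris(benzyloxy)-2-(dimethoxymethyl)phenoxy]acetate (racemic) | COC(OC)c1c(OC(C(=O)OCc2ccccc2)c2ccc(OCc3ccccc3)cc2)cc(OCc2ccccc2)c(OCc2ccccc2)c1OCc1ccccc1
F3 | step 6 | 2-[4-(benzyloxy)phenyl]-2-[3,4,5-tris(benzyloxy)-2-(dimethoxymethyl)phenoxy]acetaldehyde (racemic) | COC(OC)c1c(OC(C=O)c2ccc(OCc3ccccc3)cc2)cc(OCc2ccccc2)c(OCc2ccccc2)c1OCc1ccccc1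
F4 | step 10 | 5,6,7-tris(benzyloxy)-2-[4-(benzyloxy)phenyl]-4-oxo-4H-chromen-3-yl 2,2,2-trichloroethyl sulfate | O=c1c(OS(=O)(=O)OCC(Cl)(Cl)Cl)c(-c2ccc(OCc3ccccc3)cc2)oc2cc(OCc3ccccc3)c(OCc3ccccc3)c(OCc3ccccc3)c12
F5 | step 10 | ammonium 5,6,7-trihydroxy-2-(4-hydroxyphenyl)-4-oxo-4H-chromen-3-yl sulfate | O=c1c(OS(=O)(=O)[O-])c(-c2ccc(O)cc2)oc2cc(O)c(O)c(O)c12.[NH4+]
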